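**Retrosynthetic overview**

- The target is opened at the aryl ketone: acetal cleavage, then a Weinreb ketone synthesis from 2,4-bis(methoxymethoxy)phenyllithium and a chiral N-methoxy-N-methyl amide. The benzene ring is bought intact as 4-bromoresorcinol.
- Key disconnection: the C5–C6 bond of the octenone chain (sp3 CH2 to sp2 CH=). It is formed by a ligand-controlled anti-Markovnikov hydroalkenylation (CuH/Pd) of an achiral 3,3-divinyl amide with an (E)-alkenyl bromide.
- Enabling feature: the quaternary carbon C3 carries an ethenyl group and the C4–C5 ethylene arm. With the C5–C6 bond cut, that arm is a second ethenyl group, so C3 becomes a prochiral carbon (CH3, CH2C=O, vinyl, vinyl) with two enantiotopic vinyl groups, and the coupling itself creates the only stereocentre.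
- The diene amide comes from a Johnson–Claisen rearrangement of (E)-3-methylpent-2-en-4-yn-1-ol, alkyne semihydrogenation and amidation. The alkenyl bromide comes from carboalumination of propargyl alcohol (sets E) and γ-alkylation of a 2-silyloxyfuran.
- Rings: the furan is the only ring made, by reduction and dehydration of the bought butenolide ring (step 8), before the key step. The benzene ring is attached in step 11.

Key step: step 9

Assumption: the sense of enantiotopic-vinyl selection in step 9 cannot be assigned with certainty in advance; the route is written for whichever DTBM-SEGPHOS enantiomer proves to deliver the (3R)-amide 17.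

**Route**

Step 1
Reactants: 1 (2E)-3-methylpent-2-en-4-yn-1-ol
Product: 3 ethyl 3-ethynyl-3-methylpent-4-enoate (racemic), via ketene acetal 2 (not isolated)
Conditions: MeC(OEt)3 (5 equiv), EtCO2H (cat.), 140 °C, EtOH distilled off
Reagents that add atoms: triethyl orthoacetate, CC(OCC)(OCC)OCC
Why: Johnson–Claisen (orthoester Claisen) rearrangement: acid-catalysed exchange and loss of ethanol give ketene acetal 2, whose chair [3,3] shift delivers the acetate carbon to C3 of the allyl unit and builds the quaternary carbon (racemic, which is of no consequence because step 2 makes this carbon achiral).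

Step 2
Reactants: 3 ethyl 3-ethynyl-3-methylpent-4-enoate
Product: 4 ethyl 3-ethenyl-3-methylpent-4-enoate (achiral)
Conditions: H2 (1 atm), Pd/CaCO3 poisoned with Pb(OAc)2, quinoline, EtOAc, rt, stopped after 1 equiv H2
Reagents that add atoms: none
Why: Lindlar semihydrogenation: the terminal alkyne binds the lead-poisoned palladium surface far more strongly than a monosubstituted alkene, so hydrogen uptake should stop at the alkene, and the carbon becomes prochiral with two identical vinyl groups.

Step 3
Reactants: 4 ethyl 3-ethenyl-3-methylpent-4-enoate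
Product: 5 3-ethenyl-N-methoxy-N,3-dimethylpent-4-enamide (achiral)
Conditions: MeNH(OMe)·HCl (1.5 equiv), i-PrMgCl (3 equiv), THF, −20 → 0 °C
Reagents that add atoms: N,O-dimethylhydroxylamine hydrochloride, CNOC.Cl
Why: Weinreb amidation of an ester with the chloromagnesium amide made in the flask; the amide is chosen because it should survive CuH and NaOSiMe3 in step 9 and later accepts exactly one aryllithium.

Step 4
Reactants: 6 prop-2-yn-1-ol
Product: 8 (2E)-3-bromo-2-methylprop-2-en-1-ol, via alkenylalane 7 (not isolated)
Conditions: Me3Al (3 equiv), Cp2ZrCl2 (0.25 equiv), CH2Cl2, 0 °C → rt; then NBS, THF, −30 → 0 °C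
Reagents that add atoms: trimethylaluminium, C[Al](C)C; N-bromosuccinimide, O=C1CCC(=O)N1Br
Why: Negishi zirconium-catalysed carboalumination: syn addition of CH3–Al across the alkyne with aluminium at the terminal carbon gives alkenylalane 7, and bromodealumination with NBS proceeds with retention, which fixes the E geometry needed for the C6=C7 bond of the target.

Step 5
Reactants: 8 (2E)-3-bromo-2-methylprop-2-en-1-ol
Product: 9 (1E)-1,3-dibromo-2-methylprop-1-ene
Conditions: CBr4, PPh3, CH2Cl2, 0 °C
Reagents that add atoms: tetrabromomethane, BrC(Br)(Br)Br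
Why: Appel reaction: SN2 displacement at the primary allylic carbon through the alkoxyphosphonium salt, which leaves the alkenyl bromide and its geometry untouched.

Step 6
Reactants: 10 3-methylfuran-2(5H)-one
Product: 11 trimethyl[(3-methylfuran-2-yl)oxy]silane
Conditions: Me3SiOTf, Et3N, Et2O, 0 °C
Reagents that add atoms: trimethylsilyl trifluoromethanesulfonate, C[Si](C)(C)OS(=O)(=O)C(F)(F)F
Why: Soft enolisation (silyl dienol ether formation): triethylamine removes the acidic γ-hydrogen of the O-silylated butenolide, and the gain of furan aromaticity drives formation of the 2-silyloxyfuran.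

Step 7
Reactants: 11 trimethyl[(3-methylfuran-2-yl)oxy]silane; 9 (1E)-1,3-dibromo-2-methylprop-1-ene
Product: 12 5-[(2E)-3-bromo-2-methylprop-2-en-1-yl]-3-methylfuran-2(5H)-one (racemic)
Conditions: AgOCOCF3 (1.1 equiv), CH2Cl2, −78 °C → rt
Reagents that add atoms: none
Why: Silver-promoted vinylogous alkylation of a 2-silyloxyfuran: AgOCOCF3 activates only the allylic C–Br bond of 9, C5 of 11 attacks the CH2 terminus and trifluoroacetate removes the silyl group, while attack through C3 is disfavoured because it would create a quaternary carbon and a deconjugated lactone; the ring stereocentre forms racemic and disappears in step 8.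

Step 8
Reactants: 12 5-[(2E)-3-bromo-2-methylprop-2-en-1-yl]-3-methylfuran-2(5H)-one
Product: 14 2-[(2E)-3-bromo-2-methylprop-2-en-1-yl]-4-methylfuran, via lactol 13 (not isolated)
Conditions: i-Bu2AlH (1.1 equiv), CH2Cl2, −78 °C; then dilute aq. H2SO4, 0 °C
Reagents that add atoms: none
Why: Partial reduction and aromatisation: i-Bu2AlH stops at the lactol stage at −78 °C and acid work-up dehydrates lactol 13 to the aromatic furan (the standard butenolide-to-furan conversion), placing the side chain at C2 and the methyl group at C4; the alkenyl bromide is inert to i-Bu2AlH at this temperature.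

Step 9
Reactants: 5 3-ethenyl-N-methoxy-N,3-dimethylpent-4-enamide (3 equiv); 14 2-[(2E)-3-bromo-2-methylprop-2-en-1-yl]-4-methylfuran (limiting)
Product: 17 (3R,6E)-3-ethenyl-N-methoxy-N,3,7-trimethyl-8-(4-methylfuran-2-yl)oct-6-enamide, via alkylcopper 15 (not isolated), via alkenylpalladium bromide 16 (not isolated)
Conditions: Cu(OAc)2 (5 mol %), DTBM-SEGPHOS (5.5 mol %, enantiomer chosen for the C3 configuration of 17), [Pd(cinnamyl)Cl]2 (2 mol %), BrettPhos (4.4 mol %), MeSiH(OMe)2 (2.5 equiv), NaOSiMe3 (2 equiv), THF, 40 °C
Reagents that add atoms: none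
Why: Proposed new method: ligated CuH, formed from Cu(OAc)2, DTBM-SEGPHOS and the silane, should add irreversibly across one of the two enantiotopic vinyl groups of 5 with copper at the terminal carbon to give the primary alkylcopper 15, while oxidative addition of 14 to zerovalent palladium/BrettPhos gives 16 with retention of the E geometry; transmetalation from copper to palladium and C(sp3)–C(sp2) reductive elimination then form the C5–C6 bond, and NaOSiMe3 with the silane returns CuBr to CuH. The closest known reaction type is the dual CuH/Pd-catalysed anti-Markovnikov hydroarylation and hydroalkenylation of unactivated terminal alkenes with aryl bromides and alkenyl triflates, together with the alkene-face recognition by DTBM-SEGPHOS–CuH in asymmetric hydrofunctionalisation; what is new is the use of this hydrocupration to choose between two enantiotopic vinyl groups on a quaternary carbon. No ring is closed. The only new stereocentre, C3, is set in the hydrocupration and is controlled by the chiral bisphosphine on copper, which has to place the CH3 and CH2C(=O)N(OMe)Me substituents of the prochiral carbon differently in the two diastereomeric transition states, the Lewis-basic amide carbonyl being the larger and potentially copper-contacting group. The step needs group selectivity (ligand control, reinforced because the minor enantiomer of 17 retains the faster-reacting vinyl group and is drained into the bis-coupled by-product), mono-coupling (threefold excess of the cheap diene 5), anti-Markovnikov regiochemistry (the internal alkene carbon is flanked by the quaternary carbon) and chemoselectivity (the tertiary amide, the furan and the trisubstituted alkene are inert to CuH, which is why the aryl ketone is installed only afterwards).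

Step 10
Reactants: 18 4-bromobenzene-1,3-diol
Product: 19 1-bromo-2,4-bis(methoxymethoxy)benzene
Conditions: MOMCl (2.5 equiv), i-Pr2NEt (3 equiv), CH2Cl2, 0 °C → rt
Reagents that add atoms: chloromethyl methyl ether, COCCl
Why: O-Alkylation of both phenols with chloromethyl methyl ether under amine base (Williamson-type acetal formation); the MOM groups survive n-BuLi and stabilise the ortho-lithiated arene by chelation.

Step 11
Reactants: 19 1-bromo-2,4-bis(methoxymethoxy)benzene; 17 (3R,6E)-3-ethenyl-N-methoxy-N,3,7-trimethyl-8-(4-methylfuran-2-yl)oct-6-enamide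
Product: 22 (3R,6E)-1-[2,4-bis(methoxymethoxy)phenyl]-3-ethenyl-3,7-dimethyl-8-(4-methylfuran-2-yl)oct-6-en-1-one, via aryllithium 20 (not isolated), via tetrahedral lithium adduct 21 (not isolated)
Conditions: 19, n-BuLi (1.3 equiv), THF, −78 °C; then 17, −78 → 0 °C; aq. NH4Cl
Reagents that add atoms: none
Why: Bromine–lithium exchange followed by Weinreb ketone synthesis: aryllithium 20 adds once to the N-methoxy-N-methyl amide to give the chelated adduct 21, which releases the ketone only on aqueous work-up, so no tertiary alcohol should form; the quaternary stereocentre carries no hydrogen and cannot epimerise.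

Step 12
Reactants: 22 (3R,6E)-1-[2,4-bis(methoxymethoxy)phenyl]-3-ethenyl-3,7-dimethyl-8-(4-methylfuran-2-yl)oct-6-en-1-one
Product: 23 (3R,6E)-1-(2,4-dihydroxyphenyl)-3-ethenyl-3,7-dimethyl-8-(4-methylfuran-2-yl)oct-6-en-1-one
Conditions: conc. aq. HCl (cat.), MeOH, rt
Reagents that add atoms: none
Why: Acid-catalysed acetal exchange (MOM cleavage) with methanol as acceptor; the ortho ether is activated by the neighbouring carbonyl, and dilute acid at room temperature should leave the furan and the alkenes intact.

**Compound list**

1 | (2E)-3-methylpent-2-en-4-yn-1-ol | C#C/C(C)=C/CO | starting material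
2 | 1-ethoxy-1-{[(2E)-3-methylpent-2-en-4-yn-1-yl]oxy}ethene (ketene acetal) | C=C(OCC)OC/C=C(\C)C#C | intermediate
3 | ethyl 3-ethynyl-3-methylpent-4-enoate (racemic) | C#CC(C)(C=C)CC(=O)OCC | intermediate
4 | ethyl 3-ethenyl-3-methylpent-4-enoate (achiral) | C=CC(C)(C=C)CC(=O)OCC | intermediate
5 | 3-ethenyl-N-methoxy-N,3-dimethylpent-4-enamide (achiral) | C=CC(C)(C=C)CC(=O)N(C)OC | intermediate
6 | prop-2-yn-1-ol | C#CCO | starting material
7 | [(1E)-3-(dimethylalumanyloxy)-2-methylprop-1-en-1-yl]dimethylalumane (alkenylalane) | C[Al](C)/C=C(\C)CO[Al](C)C | intermediate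
8 | (2E)-3-bromo-2-methylprop-2-en-1-ol | Br/C=C(\C)CO | intermediate
9 | (1E)-1,3-dibromo-2-methylprop-1-ene | Br/C=C(\C)CBr | intermediate
10 | 3-methylfuran-2(5H)-one | CC1=CCOC1=O | starting material
11 | trimethyl[(3-methylfuran-2-yl)oxy]silane | Cc1ccoc1O[Si](C)(C)C | intermediate
12 | 5-[(2E)-3-bromo-2-methylprop-2-en-1-yl]-3-methylfuran-2(5H)-one (racemic) | CC1=CC(C/C(C)=C/Br)OC1=O | intermediate
13 | 5-[(2E)-3-bromo-2-methylprop-2-en-1-yl]-3-methyl-2,5-dihydrofuran-2-ol (lactol, diastereomer mixture) | CC1=CC(C/C(C)=C/Br)OC1O | intermediate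
14 | 2-[(2E)-3-bromo-2-methylprop-2-en-1-yl]-4-methylfuran | Br/C=C(\C)Cc1cc(C)co1 | intermediate
15 | (3S)-5-cuprio-3-ethenyl-N-methoxy-N,3-dimethylpentanamide, monovalent copper bearing DTBM-SEGPHOS (ligand not drawn; S only through the CIP rank of copper, same spatial arrangement as in 17) | C=C[C@](C)(CC[Cu])CC(=O)N(C)OC | intermediate
16 | bromo[(1E)-2-methyl-3-(4-methylfuran-2-yl)prop-1-en-1-yl]palladium, divalent palladium bearing BrettPhos (ligand not drawn) | Br[Pd]/C=C(\C)Cc1cc(C)co1 | intermediate
17 | (3R,6E)-3-ethenyl-N-methoxy-N,3,7-trimethyl-8-(4-methylfuran-2-yl)oct-6-enamide | C=C[C@](C)(CC/C=C(\C)Cc1cc(C)co1)CC(=O)N(C)OC | intermediate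
18 | 4-bromobenzene-1,3-diol | Oc1ccc(Br)c(O)c1 | starting material
19 | 1-bromo-2,4-bis(methoxymethoxy)benzene | COCOc1ccc(Br)c(OCOC)c1 | intermediate
20 | [2,4-bis(methoxymethoxy)phenyl]lithium | COCOc1ccc([Li])c(OCOC)c1 | intermediate
21 | lithium (3R,6E)-1-[2,4-bis(methoxymethoxy)phenyl]-3-ethenyl-1-[methoxy(methyl)amino]-3,7-dimethyl-8-(4-methylfuran-2-yl)oct-6-en-1-olate (both C1 epimers) | C=C[C@](C)(CC/C=C(\C)Cc1cc(C)co1)CC(O[Li])(N(C)OC)c1ccc(OCOC)cc1OCOC | intermediate
22 | (3R,6E)-1-[2,4-bis(methoxymethoxy)phenyl]-3-ethenyl-3,7-dimethyl-8-(4-methylfuran-2-yl)oct-6-en-1-one | C=C[C@](C)(CC/C=C(\C)Cc1cc(C)co1)CC(=O)c1ccc(OCOC)cc1OCOC | intermediate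
23 | (3R,6E)-1-(2,4-dihydroxyphenyl)-3-ethenyl-3,7-dimethyl-8-(4-methylfuran-2-yl)oct-6-en-1-one | C=C[C@](C)(CC/C=C(\C)Cc1cc(C)co1)CC(=O)c1ccc(O)cc1O | target

**Step count and risks**

Total step count: 12. Longest linear sequence: 7 steps (steps 4, 5, 7, 8, 9, 11, 12, from prop-2-yn-1-ol).

Steps most likely to fail:

1. Step 9 (Proposed new method). The copper hydride may discriminate poorly between the two enantiotopic vinyl groups, or may reduce the alkenyl bromide before it reaches palladium. Fallback with known chemistry, setting out from 5 and 14: 9-BBN-H (0.5 equiv relative to 5, THF, 0 °C → rt) hydroborates one vinyl group to racemic 5-(9-borabicyclo[3.3.1]nonan-9-yl)-3-ethenyl-N-methoxy-N,3-dimethylpentanamide F1. This is coupled in the same flask with 14 by B-alkyl Suzuki–Miyaura coupling (Pd(dppf)Cl2, aq. K3PO4, THF/DMF, rt) to racemic (6E)-3-ethenyl-N-methoxy-N,3,7-trimethyl-8-(4-methylfuran-2-yl)oct-6-enamide F2. Preparative chromatography on a chiral stationary phase then separates the (3R)-enantiomer, which is 17 and rejoins the route there, from (3S,6E)-3-ethenyl-N-methoxy-N,3,7-trimethyl-8-(4-methylfuran-2-yl)oct-6-enamide F3.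

2. Step 7. Silver-assisted ionisation of the electron-poor bromoallyl bromide may be slow, so that the silyloxyfuran is lost by protodesilylation; attack through C3 or erosion of the alkene geometry through an allyl cation are also possible. Fallback, setting out from 9 and purchased 3-methylfuran F4: iridium-catalysed C–H borylation ([Ir(OMe)(cod)]2, 4,4′-di-tert-butyl-2,2′-bipyridine, B2pin2, hexane, rt) at the unhindered C5–H gives 4,4,5,5-tetramethyl-2-(4-methylfuran-2-yl)-1,3,2-dioxaborolane F5. Suzuki–Miyaura allylation with 9 (Pd(PPh3)4, K3PO4, THF/H2O, rt), in which zerovalent palladium inserts into the allylic C–Br bond in preference to the alkenyl C–Br bond, comes back to the route at 14 and bypasses 11, 12 and 13.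

3. Step 12. Acid may open or oligomerise the electron-rich 2,4-dialkylfuran before both acetals are cleaved. Fallback, setting out from 18 and 17, with protecting groups removed under neutral conditions: 18 is bis-allylated (allyl bromide, K2CO3, acetone, reflux) to 1-bromo-2,4-bis(prop-2-en-1-yloxy)benzene F6. Bromine–lithium exchange (n-BuLi, THF, −78 °C) gives [2,4-bis(prop-2-en-1-yloxy)phenyl]lithium F7, which is added to 17 at −78 °C to give (3R,6E)-1-[2,4-bis(prop-2-en-1-yloxy)phenyl]-3-ethenyl-3,7-dimethyl-8-(4-methylfuran-2-yl)oct-6-en-1-one F8. Pd(PPh3)4 (cat.) with morpholine in THF at rt removes both allyl groups and comes back to the route at 23.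

Further compounds
F1 | step 9 | 5-(9-borabicyclo[3.3.1]nonan-9-yl)-3-ethenyl-N-methoxy-N,3-dimethylpentanamide (racemic) | C=CC(C)(CCB1C2CCCC1CCC2)CC(=O)N(C)OC
F2 | step 9 | racemic (6E)-3-ethenyl-N-methoxy-N,3,7-trimethyl-8-(4-methylfuran-2-yl)oct-6-enamide | C=CC(C)(CC/C=C(\C)Cc1cc(C)co1)CC(=O)N(C)OC
F3 | step 9 | (3S,6E)-3-ethenyl-N-methoxy-N,3,7-trimethyl-8-(4-methylfuran-2-yl)oct-6-enamide | C=C[C@@](C)(CC/C=C(\C)Cc1cc(C)co1)CC(=O)N(C)OC
F4 | step 7 | 3-methylfuran (purchased) | Cc1ccoc1
F5 | step 7 | 4,4,5,5-tetramethyl-2-(4-methylfuran-2-yl)-1,3,2-dioxaborolane | Cc1coc(B2OC(C)(C)C(C)(C)O2)c1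
F6 | step 12 | 1-bromo-2,4-bis(prop-2-en-1-yloxy)benzene | C=CCOc1ccc(Br)c(OCC=C)c1
F7 | step 12 | [2,4-bis(prop-2-en-1-yloxy)phenyl]lithium | [Li]c1ccc(OCC=C)cc1OCC=C
F8 | step 12 | (3R,6E)-1-[2,4-bis(prop-2-en-1-yloxy)phenyl]-3-ethenyl-3,7-dimethyl-8-(4-methylfuran-2-yl)oct-6-en-1-one | C=C[C@](C)(CC/C=C(\C)Cc1cc(C)co1)CC(=O)c1ccc(OCC=C)cc1OCC=C
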